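**Retrosynthetic overview** (azulene numbering: ring A = C1(iPr)=C8a, C2(OAng), C3, C3a(Me); ring B = C3a, C4, C5(=O), C6(Me)(OAng), C7, C8, C8a)
1. Target 22 ⇐ diol 20 (double angeloylation) ⇐ enol triflate 17 (isopropyl by Negishi coupling) ⇐ hydroazulene-1,5-dione 16.
2. Key disconnections: C4–C5 and C3a–C8a, made together by an intramolecular de Mayo [2+2] photocycloaddition of enol carbonate 12; retro-aldol cleavage of the C5–C8a bond of the resulting cyclobutanol then expands a cyclopentanone into ring B.
3. Enabling feature: the ring B ketone C5 and C1 of ring A are 1,5-related through C4–C3a–C8a. With C1 at the ketone level this is a 1,5-diketone, the retron of a cyclobutanol retro-aldol, so C5–C6–C7–C8–C8a can start as a cyclopentanone and the C3a=C4 methallyl alkene is inserted into its C5–C8a bond.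
4. 12 ⇐ crossed Claisen condensation of cyclopentanone 6 (C6 stereocentre from (R)-2-methylglycidol, ring by Rh hydroacylation) with ester 10 (C2 stereocentre from an asymmetric glyoxylate-ene reaction).
5. Ring order: cyclopentanone C5–C8a first; cyclobutane and ring A in the key step; ring B by fragmentation.

Key step: step 9

Remark: compounds 1, 2, 7, 8, 18 and 21 are taken as commercial, and the azulene numbers of the final skeleton are used for all intermediates.

**Step 1**
Reactants: 1 (R)-2-methylglycidol; 2 vinylmagnesium bromide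
Product: 3 (S)-2-methylpent-4-ene-1,2-diol
Conditions: 2 (2.5 equiv), CuI (10 mol%), THF, −30 → 0 °C; aq NH4Cl
Reagents that add atoms: none
Why: Copper-catalysed SN2 opening of the epoxide at its CH2 terminus; the quaternary centre is untouched (the Payne rearrangement of this alkoxide is degenerate), so the (R)-epoxide should give the (S)-diol, the future C6.

**Step 2**
Reactants: 3 (S)-2-methylpent-4-ene-1,2-diol
Product: 4 (S)-2-methyl-1,2-bis(trimethylsilyloxy)pent-4-ene
Conditions: TMSCl, imidazole, DMF, 0 °C → rt
Reagents that add atoms: chlorotrimethylsilane, C[Si](C)(C)Cl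
Why: Standard silylation; the small TMS group also caps the tertiary alcohol, which must stay masked through step 9.

**Step 3**
Reactants: 4 (S)-2-methyl-1,2-bis(trimethylsilyloxy)pent-4-ene
Product: 5 (S)-2-methyl-2-(trimethylsilyloxy)pent-4-enal
Conditions: (COCl)2, DMSO, CH2Cl2, −78 → −30 °C; Et3N, −78 °C → rt
Reagents that add atoms: none
Why: Swern oxidation acts directly on a primary trimethylsilyl ether, while the tertiary silyl ether cannot be oxidised and stays; the quaternary α-carbon cannot epimerise.

**Step 4**
Reactants: 5 (S)-2-methyl-2-(trimethylsilyloxy)pent-4-enal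
Product: 6 (S)-2-methyl-2-(trimethylsilyloxy)cyclopentan-1-one
Conditions: [Rh(Ph2PCH2CH2PPh2)]ClO4 (5 mol%), CH2Cl2, rt
Reagents that add atoms: none
Why: Rhodium-catalysed intramolecular hydroacylation of a 4-pentenal (acyl–Rh–H, anti-Markovnikov insertion, C–C reductive elimination) closes the cyclopentanone; the stereocentre is not involved.

**Step 5**
Reactants: 7 ethyl glyoxylate; 8 isobutene
Product: 9 ethyl (S)-2-hydroxy-4-methylpent-4-enoate
Conditions: TiCl2(OiPr)2/(S)-BINOL (10 mol%), 4 Å MS, CH2Cl2, −30 °C
Reagents that add atoms: none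
Why: Catalytic asymmetric glyoxylate-ene reaction; BINOL–titanium catalysts of (R) configuration deliver the (R)-hydroxy ester with 1,1-disubstituted alkenes, so the (S)-ligand should set the (S)-carbinol, the future C2.

**Step 6**
Reactants: 9 ethyl (S)-2-hydroxy-4-methylpent-4-enoate
Product: 10 ethyl (S)-2-(tert-butyldimethylsilyloxy)-4-methylpent-4-enoate
Conditions: TBSCl, imidazole, DMF, rt
Reagents that add atoms: tert-butyldimethylsilyl chloride, CC(C)(C)[Si](C)(C)Cl
Why: Standard silylation; the bulky silyl ether later directs the photocycloaddition (step 9) and the enolisation (step 11).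

**Step 7**
Reactants: 6 (S)-2-methyl-2-(trimethylsilyloxy)cyclopentan-1-one; 10 ethyl (S)-2-(tert-butyldimethylsilyloxy)-4-methylpent-4-enoate
Product: 11 (2S)-5-[(2S)-2-(tert-butyldimethylsilyloxy)-4-methylpent-4-enoyl]-2-methyl-2-(trimethylsilyloxy)cyclopentan-1-one
Conditions: 6, LiN(SiMe3)2 (2.2 equiv), THF, −78 °C; then 10, −78 → −30 °C; aq NH4Cl
Reagents that add atoms: none
Why: Crossed Claisen condensation: 6 can enolise only at its CH2 side, the α-silyloxy ester is an activated and poorly enolisable acceptor, and the second equivalent of base stores the product as its diketonate, which drives the reaction and protects the α-silyloxy stereocentre.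

**Step 8**
Reactants: 11 β-diketone
Product: 12 benzyl (5S)-2-[(2S)-2-(tert-butyldimethylsilyloxy)-4-methylpent-4-enoyl]-5-methyl-5-(trimethylsilyloxy)cyclopent-1-en-1-yl carbonate
Conditions: ClCO2Bn, pyridine, CH2Cl2, 0 °C
Reagents that add atoms: benzyl chloroformate, O=C(Cl)OCc1ccccc1
Why: O-acylation of the chelated enol (enol carbonate formation) at the ring oxygen should give the cyclopentenyl carbonate, which fixes the enol double bond between C5 and C8a as required for ring expansion.

**Step 9**
Reactants: 12 enol carbonate
Product: 13 tricyclic photoadduct (benzyl carbonate of the cyclobutanol; cyclobutane C4–C5–C8a–C3a cis-fused to both five-membered rings, C4 syn to the C6 silyloxy group, 3a-methyl cis to the C2 silyloxy group)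
Conditions: hν (medium-pressure Hg lamp, Pyrex, λ > 290 nm), degassed cyclohexane (0.005 M), rt
Reagents that add atoms: none
Why: Excitation of the β-acyloxy enone gives a triplet that first bonds C8a to C3a (five-membered ring, rule of five) and then closes the 1,4-biradical between C5 and C4 to the cyclobutane. The closest known reaction type is the intramolecular de Mayo [2+2] photocycloaddition of enol esters and enol carbonates of 2-acylcyclopentanones that carry the alkene on the acyl chain. Ring A (C1–C2–C3–C3a–C8a) closes in the 5-exo-trig mode onto the internal alkene carbon and the cyclobutane by radical recombination; both new ring fusions must be cis because the three-atom tether delivers C3a and C4 to the same face. The quaternary centre C3a (and with it C8a and C5) is set by the C2 stereocentre, whose silyloxy group should take the exo, pseudo-equatorial position on the forming ring so that the 3a-methyl ends up cis to it; C6 is matched, because on this face the alkene passes the small oxygen substituent and not the methyl group. The step needs fused rather than crossed regiochemistry, secured by the 1,6-diene spacing and the ring-fixed enol double bond, and facial selectivity, secured by the two matched stereocentres.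

**Step 10**
Reactants: 13 tricyclic photoadduct
Product: 16 (2S,3aR,6S)-2-(tert-butyldimethylsilyloxy)-6-hydroxy-3a,6-dimethylperhydroazulene-1,5-dione (C8a epimers), via cyclobutanol 14 (not isolated), via trimethylsilyl ether diketone 15 (not isolated)
Conditions: H2 (1 atm), Pd/C, EtOAc, rt; then citric acid, MeOH, rt
Reagents that add atoms: none
Why: Hydrogenolysis of the benzyl carbonate releases CO2 and the cyclobutanol, a strained β-hydroxy ketone that should undergo retro-aldol cleavage of C5–C8a to ring B under neutral conditions (so C2 is not epimerised); mild acidic methanolysis then removes only the tertiary trimethylsilyl ether.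

**Step 11**
Reactants: 16 hydroxy diketone
Product: 17 (2S,3aR,6S)-2-(tert-butyldimethylsilyloxy)-6-hydroxy-3a,6-dimethyl-5-oxo-2,3,3a,4,5,6,7,8-octahydroazulen-1-yl trifluoromethanesulfonate
Conditions: KN(SiMe3)2 (2.2 equiv), THF, −78 °C; then PhNTf2, −78 → 0 °C
Reagents that add atoms: N-phenylbis(trifluoromethanesulfonimide), O=S(=O)(N(c1ccccc1)S(=O)(=O)C(F)(F)F)C(F)(F)F
Why: Regioselective enolate O-triflation: the first equivalent of base forms the C6 alkoxide, which disfavours enolisation of the adjacent C5 ketone, and kinetic deprotonation of the C1 ketone should occur at C8a–H and not at the silyloxy-bearing C2–H, giving the tetrasubstituted enol triflate and removing the C8a stereocentre.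

**Step 12**
Reactants: 17 enol triflate; 18 isopropylzinc bromide
Product: 19 (2S,3aR,6S)-2-(tert-butyldimethylsilyloxy)-6-hydroxy-1-isopropyl-3a,6-dimethyl-3,3a,4,6,7,8-hexahydroazulen-5(2H)-one
Conditions: 18 (3 equiv), Pd(OAc)2 (5 mol%), CPhos (10 mol%), LiCl, THF/toluene, rt → 40 °C
Reagents that add atoms: none
Why: Negishi coupling of a secondary alkylzinc with an alkenyl triflate; the biarylphosphine ligand makes reductive elimination faster than β-hydride elimination so the branched isopropyl group is kept, and the organozinc tolerates the ketone and the tertiary alcohol.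

**Step 13**
Reactants: 19 silyl ether
Product: 20 (2S,3aR,6S)-2,6-dihydroxy-1-isopropyl-3a,6-dimethyl-3,3a,4,6,7,8-hexahydroazulen-5(2H)-one
Conditions: Bu4NF, AcOH (1 equiv), THF, 0 °C → rt
Reagents that add atoms: none
Why: Fluoride cleavage of the silyl ether; buffering with AcOH avoids base-induced α-ketol rearrangement and ionisation of the allylic alcohol.

**Step 14**
Reactants: 20 diol; 21 angelic anhydride
Product: 22 target CNP0193302.1, (2S,3aR,6S)-1-isopropyl-3a,6-dimethyl-5-oxo-2,3,3a,4,5,6,7,8-octahydroazulene-2,6-diyl bis[(Z)-2-methylbut-2-enoate]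
Conditions: LiN(SiMe3)2 (2.2 equiv), THF, −78 °C; then 21 (3 equiv), −78 → 0 °C
Reagents that add atoms: none
Why: Acylation of the dilithium dialkoxide with the anhydride at low temperature; no nucleophilic amine or acylpyridinium is present, so the (Z)-ester should not isomerise to the tiglate, and both the allylic secondary and the tertiary α-ketol oxygen are acylated.

**Compound list**
1 | (R)-2-methylglycidol, [(2R)-2-methyloxiran-2-yl]methanol | OC[C@]1(C)CO1 | starting material
2 | vinylmagnesium bromide | C=C[Mg]Br | starting material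
3 | (S)-2-methylpent-4-ene-1,2-diol | OC[C@@](C)(O)CC=C | intermediate
4 | (S)-2-methyl-1,2-bis(trimethylsilyloxy)pent-4-ene | C[Si](C)(C)OC[C@@](C)(O[Si](C)(C)C)CC=C | intermediate
5 | (S)-2-methyl-2-(trimethylsilyloxy)pent-4-enal | O=C[C@@](C)(O[Si](C)(C)C)CC=C | intermediate
6 | (S)-2-methyl-2-(trimethylsilyloxy)cyclopentan-1-one | O=C1CCC[C@]1(C)O[Si](C)(C)C | intermediate
7 | ethyl glyoxylate | CCOC(=O)C=O | starting material
8 | isobutene (2-methylpropene) | CC(C)=C | starting material
9 | ethyl (S)-2-hydroxy-4-methylpent-4-enoate | CCOC(=O)[C@@H](O)CC(C)=C | intermediate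
10 | ethyl (S)-2-(tert-butyldimethylsilyloxy)-4-methylpent-4-enoate | CCOC(=O)[C@@H](O[Si](C)(C)C(C)(C)C)CC(C)=C | intermediate
11 | (2S)-5-[(2S)-2-(tert-butyldimethylsilyloxy)-4-methylpent-4-enoyl]-2-methyl-2-(trimethylsilyloxy)cyclopentan-1-one (enolised β-diketone, drawn as diketo form; C5 not fixed) | O=C1C(C(=O)[C@@H](O[Si](C)(C)C(C)(C)C)CC(C)=C)CC[C@]1(C)O[Si](C)(C)C | intermediate
12 | benzyl (5S)-2-[(2S)-2-(tert-butyldimethylsilyloxy)-4-methylpent-4-enoyl]-5-methyl-5-(trimethylsilyloxy)cyclopent-1-en-1-yl carbonate | O=C(OCc1ccccc1)OC1=C(C(=O)[C@@H](O[Si](C)(C)C(C)(C)C)CC(C)=C)CC[C@]1(C)O[Si](C)(C)C | intermediate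
13 | tricyclic photoadduct: benzyl carbonate at C5 of the cyclobutane C4–C5–C8a–C3a, cis-fused to the C5–C6–C7–C8–C8a cyclopentane (C4 syn to 6-OTMS) and to the C1–C2–C3–C3a–C8a cyclopentanone (3a-methyl cis to 2-OTBS) | O=C(OCc1ccccc1)O[C@@]12C[C@@]3(C)C[C@H](O[Si](C)(C)C(C)(C)C)C(=O)[C@@]13CC[C@]2(C)O[Si](C)(C)C | intermediate
14 | cyclobutanol (13 without the benzyloxycarbonyl group) | O[C@@]12C[C@@]3(C)C[C@H](O[Si](C)(C)C(C)(C)C)C(=O)[C@@]13CC[C@]2(C)O[Si](C)(C)C | intermediate (not isolated)
15 | (2S,3aR,6S)-2-(tert-butyldimethylsilyloxy)-3a,6-dimethyl-6-(trimethylsilyloxy)perhydroazulene-1,5-dione (C8a epimers) | O=C1C[C@@]2(C)C[C@H](O[Si](C)(C)C(C)(C)C)C(=O)C2CC[C@]1(C)O[Si](C)(C)C | intermediate (not isolated)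
16 | (2S,3aR,6S)-2-(tert-butyldimethylsilyloxy)-6-hydroxy-3a,6-dimethylperhydroazulene-1,5-dione (C8a epimers) | O=C1C[C@@]2(C)C[C@H](O[Si](C)(C)C(C)(C)C)C(=O)C2CC[C@]1(C)O | intermediate
17 | (2S,3aR,6S)-2-(tert-butyldimethylsilyloxy)-6-hydroxy-3a,6-dimethyl-5-oxo-2,3,3a,4,5,6,7,8-octahydroazulen-1-yl trifluoromethanesulfonate | O=C1C[C@@]2(C)C[C@H](O[Si](C)(C)C(C)(C)C)C(OS(=O)(=O)C(F)(F)F)=C2CC[C@]1(C)O | intermediate
18 | isopropylzinc bromide | CC(C)[Zn]Br | starting material
19 | (2S,3aR,6S)-2-(tert-butyldimethylsilyloxy)-6-hydroxy-1-isopropyl-3a,6-dimethyl-3,3a,4,6,7,8-hexahydroazulen-5(2H)-one | O=C1C[C@@]2(C)C[C@H](O[Si](C)(C)C(C)(C)C)C(C(C)C)=C2CC[C@]1(C)O | intermediate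
20 | (2S,3aR,6S)-2,6-dihydroxy-1-isopropyl-3a,6-dimethyl-3,3a,4,6,7,8-hexahydroazulen-5(2H)-one | O=C1C[C@@]2(C)C[C@H](O)C(C(C)C)=C2CC[C@]1(C)O | intermediate
21 | angelic anhydride, (Z)-2-methylbut-2-enoic anhydride | C/C=C(/C)C(=O)OC(=O)/C(C)=C\C | starting material
22 | CNP0193302.1, (2S,3aR,6S)-1-isopropyl-3a,6-dimethyl-5-oxo-2,3,3a,4,5,6,7,8-octahydroazulene-2,6-diyl bis[(Z)-2-methylbut-2-enoate] | C/C=C(/C)C(=O)O[C@H]1C[C@]2(C)CC(=O)[C@@](C)(OC(=O)/C(C)=C\C)CCC2=C1C(C)C | target

**Step count and risks**
Total steps: 14. Longest linear sequence: 12 (steps 1–4, then 7–14).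

Steps most likely to fail:

1. Step 9. What may go wrong: erosion of facial selectivity when the benzyl carbonate crowds the ring stereocentre, or loss of material by 1,3-acyl (photo-Fries) migration of the enol carbonate. A wrong regiochemistry of O-acylation in step 8 would show up here as crossed cycloaddition. Fallback: the classical free-enol de Mayo reaction, which sets out from 11 and needs no enol derivative. The hydrogen-bonded enol of 11 is irradiated (Pyrex, cyclohexane); cyclobutanol 14 forms directly and fragments in the same flask to 15, which is desilylated with citric acid in MeOH to return at 16. No new compound is made (F0). This fallback does not correct a wrong facial preference that is intrinsic to the two stereocentres.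

2. Step 12. What may go wrong: slow oxidative addition at the hindered tetrasubstituted triflate, and β-hydride elimination or isomerisation of the isopropyl–palladium intermediate (reduced or n-propyl product). Fallback: setting out from 17, a Suzuki coupling with isopropenylboronic acid pinacol ester (Pd(PPh3)4, K3PO4, dioxane/H2O, 80 °C) should give the isopropenyl diene F1. Chemoselective hydrogenation of its 1,1-disubstituted alkene (RhCl(PPh3)3, H2, benzene/EtOH), with the tetrasubstituted ring alkene left alone, returns at 19.

3. Step 14. What may go wrong: Z to E isomerisation of the angelate (tiglate formation) during slow acylation of the tertiary alkoxide, or incomplete acylation of the hindered tertiary α-ketol. Fallback: setting out from 20, both hydroxyls are esterified with the saturated acid 2-[bis(2,2,2-trifluoroethoxy)phosphoryl]propanoic acid (DCC, DMAP, CH2Cl2) to give the bis(phosphonopropionate) F2. A double Still–Gennari olefination with acetaldehyde (KN(SiMe3)2, 18-crown-6, THF, −78 °C) then builds both (Z)-2-methylbut-2-enoates on the molecule and returns at 22.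

**Further compounds**
F0 | step 9 | none | none
F1 | step 12 | (2S,3aR,6S)-2-(tert-butyldimethylsilyloxy)-6-hydroxy-3a,6-dimethyl-1-(prop-1-en-2-yl)-3,3a,4,6,7,8-hexahydroazulen-5(2H)-one | O=C1C[C@@]2(C)C[C@H](O[Si](C)(C)C(C)(C)C)C(C(C)=C)=C2CC[C@]1(C)O
F2 | step 14 | (2S,3aR,6S)-1-isopropyl-3a,6-dimethyl-5-oxo-2,3,3a,4,5,6,7,8-octahydroazulene-2,6-diyl bis{2-[bis(2,2,2-trifluoroethoxy)phosphoryl]propanoate} | O=C1C[C@@]2(C)C[C@H](OC(=O)C(C)P(=O)(OCC(F)(F)F)OCC(F)(F)F)C(C(C)C)=C2CC[C@]1(C)OC(=O)C(C)P(=O)(OCC(F)(F)F)OCC(F)(F)F
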